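**Retrosynthetic overview**
1. Numbering used here: C1 = CHO, C2 = its alkene carbon, C3–C5 = oxypropyl chain (C3–O-stearoyl), ring C6–C11 (C6 = CH with the chain, C7 = ring carbon of the exocyclic alkene, C10 = C(OH)CH3, C11 = quaternary C–CH3), side chain C12–C24 with C16–OH.
2. End game: stearate on C3–OH; enal C1/C2 from isopropenyl addition to a C7 ketone and oxidative 1,3-transposition; C3–C5 from an allyl group on C6.
3. Key disconnection C11–C12 (with C6–C5 in the same flask). C11 is β to the latent C7 carbonyl of the six-membered ring and sits next to C10, whose tertiary OH is cis to C12. Ring C6–C11 is therefore a 4-hydroxy-3,4-dimethylcyclohex-2-enone that can take the side-chain Grignard reagent by alkoxide-directed 1,4-delivery, and the resulting C7 enolate is allylated at C6.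
4. Fragments: enone 7 from 3-ethoxycyclohex-2-enone (α′-methylation, asymmetric enolate hydroxylation, MeLi/transposition); iodide 20 from geranyl p-tolyl sulfone and an (E)-2-methylenal, with C16 set by CBS reduction.
5. Ring order: the single carbocycle is present from starting material 1 and no ring is formed; 7 and 20 are made separately, joined in step 14, and finished in five steps.

Key step: step 14

Assumption: in step 2 the (−)-(camphorsulfonyl)oxaziridine is taken to deliver the (S)-carbinol, by analogy with the known sense for the closely related 2-methyl-1-tetralone enolate; if the sense is opposite, the (+)-antipode is used.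
Abbreviation: SC = (3E,5R,7E)-5-(tert-butyldimethylsilyloxy)-4,8,12-trimethyltrideca-3,7,11-trien-1-yl (C12–C24).

**Route**

Step 1
Reactants: 1 3-ethoxycyclohex-2-en-1-one
Product: 3 (±)-3-ethoxy-6-methylcyclohex-2-en-1-one, via lithium enolate 2 (not isolated)
Conditions: LiN(i-Pr)2, THF, −78 °C; MeI, −78 to 0 °C
Reagents that add atoms: iodomethane IC
Why: Kinetic α′-deprotonation of the vinylogous ester and C-methylation of enolate 2 (Stork–Danheiser alkylation) should give 3 as a racemate whose stereocentre is erased in step 2.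

Step 2
Reactants: 3 (±)-3-ethoxy-6-methylcyclohex-2-en-1-one
Product: 5 (S)-3-ethoxy-6-hydroxy-6-methylcyclohex-2-en-1-one, via sodium enolate 4 (not isolated)
Conditions: NaN(SiMe3)2, THF, −78 °C; (−)-(camphorsulfonyl)oxaziridine, −78 °C; NH4Cl aq
Reagents that add atoms: (−)-(camphorsulfonyl)oxaziridine CC1(C)[C@H]2CC[C@@]13CS(=O)(=O)N4O[C@]34C2
Why: Electrophilic hydroxylation of the tetrasubstituted enolate 4 by an enantiopure N-sulfonyloxaziridine (asymmetric enolate oxidation) should create the C10 carbinol, with its (S) configuration set by the reagent.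

Step 3
Reactants: 5 (S)-3-ethoxy-6-hydroxy-6-methylcyclohex-2-en-1-one
Product: 7 (S)-4-hydroxy-3,4-dimethylcyclohex-2-en-1-one, via dilithium diolate 6 (not isolated)
Conditions: MeLi (2.5 equiv), THF, −78 to 0 °C; 1 M HCl, 0 °C to rt
Reagents that add atoms: methyllithium [Li]C; water O
Why: 1,2-Addition of MeLi to the ketone followed by acid hydrolysis of the enol ether with allylic transposition (Stork–Danheiser enone synthesis) should give the 3-methyl enone with the C10 stereocentre untouched.

Step 4
Reactants: 8 3-[(4-methoxybenzyl)oxy]propan-1-ol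
Product: 9 3-[(4-methoxybenzyl)oxy]propanal
Conditions: Dess–Martin periodinane, NaHCO3, CH2Cl2, 0 °C to rt
Reagents that add atoms: none
Why: Dess–Martin oxidation of a primary alcohol under buffered conditions should give the aldehyde without β-elimination of the benzylic ether.

Step 5
Reactants: 9 3-[(4-methoxybenzyl)oxy]propanal
Product: 10 (E)-5-[(4-methoxybenzyl)oxy]-2-methylpent-2-enal
Conditions: Ph3P=C(CH3)CHO, toluene, 80 °C
Reagents that add atoms: 2-(triphenylphosphoranylidene)propanal CC(C=O)=P(c1ccccc1)(c1ccccc1)c1ccccc1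
Why: Wittig reaction with a formyl-stabilized ylide should give the (E)-2-methylenal (C14=C15) under the usual thermodynamic control for stabilized ylides.

Step 6
Reactants: 11 geranyl bromide
Product: 12 geranyl p-tolyl sulfone
Conditions: sodium p-toluenesulfinate (NaO2SC6H4CH3), DMF, rt
Reagents that add atoms: sodium p-toluenesulfinate Cc1ccc(S(=O)[O-])cc1.[Na+]
Why: SN2 S-alkylation of the sulfinate by the primary allylic bromide should keep the (E)-alkene.

Step 7
Reactants: 12 geranyl p-tolyl sulfone; 10 (E)-5-[(4-methoxybenzyl)oxy]-2-methylpent-2-enal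
Product: 14 (3E,7E)-1-[(4-methoxybenzyl)oxy]-4,8,12-trimethyl-6-(p-tolylsulfonyl)trideca-3,7,11-trien-5-ol (diastereomer mixture), via lithiated sulfone 13 (not isolated)
Conditions: n-BuLi, THF, −78 °C; then 10, −78 °C; NH4Cl aq
Reagents that add atoms: none
Why: The α-sulfonyl allyl anion 13 adds 1,2 and at its α-carbon to the enal (sulfone carbanion addition, first half of a Julia-type coupling) to form C16–C17, and the two unselectively formed stereocentres are removed in steps 8 and 9.

Step 8
Reactants: 14 β-hydroxy sulfone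
Product: 15 (3E,7E)-1-[(4-methoxybenzyl)oxy]-4,8,12-trimethyl-6-(p-tolylsulfonyl)trideca-3,7,11-trien-5-one
Conditions: Dess–Martin periodinane, NaHCO3, CH2Cl2, rt
Reagents that add atoms: none
Why: Dess–Martin oxidation of the secondary allylic alcohol should give the β-keto sulfone under non-basic conditions.

Step 9
Reactants: 15 β-keto sulfone
Product: 16 (3E,7E)-1-[(4-methoxybenzyl)oxy]-4,8,12-trimethyltrideca-3,7,11-trien-5-one
Conditions: SmI2 (2.5 equiv), THF/MeOH, −78 °C
Reagents that add atoms: none
Why: Reductive cleavage of the α-sulfonyl ketone by divalent samarium (SmI2 desulfonylation) with kinetic α-protonation of the enolate should give the skipped enone without moving the C18=C19 double bond.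

Step 10
Reactants: 16 enone
Product: 17 (3E,5R,7E)-1-[(4-methoxybenzyl)oxy]-4,8,12-trimethyltrideca-3,7,11-trien-5-ol
Conditions: (S)-2-methyl-CBS-oxazaborolidine (20 mol%), catecholborane, toluene, −78 °C
Reagents that add atoms: none
Why: In the Corey–Bakshi–Shibata reduction the α-branched alkenyl group acts as the large substituent, so the (S)-catalyst should deliver hydride to give the (R)-allylic alcohol at C16.

Step 11
Reactants: 17 allylic alcohol
Product: 18 tert-butyldimethylsilyl ether of 17
Conditions: t-BuMe2SiCl, imidazole, DMF, rt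
Reagents that add atoms: tert-butyldimethylsilyl chloride CC(C)(C)[Si](C)(C)Cl
Why: Standard silyl ether formation protects the C16 alcohol without touching its configuration.

Step 12
Reactants: 18 silyl ether
Product: 19 (3E,5R,7E)-5-(tert-butyldimethylsilyloxy)-4,8,12-trimethyltrideca-3,7,11-trien-1-ol
Conditions: DDQ, CH2Cl2/pH 7 buffer, 0 °C
Reagents that add atoms: none
Why: Oxidative cleavage of the 4-methoxybenzyl ether by DDQ should leave the silyl ether and the trisubstituted alkenes intact.

Step 13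
Reactants: 19 primary alcohol
Product: 20 (3E,5R,7E)-5-(tert-butyldimethylsilyloxy)-1-iodo-4,8,12-trimethyltrideca-3,7,11-triene
Conditions: I2, PPh3, imidazole, CH2Cl2, 0 °C
Reagents that add atoms: iodine [I][I]
Why: Appel-type iodination of the primary alcohol (PPh3/I2/imidazole) proceeds by SN2 at C12 and does not affect C16.

Step 14
Reactants: 20 side-chain iodide; 7 (S)-4-hydroxy-3,4-dimethylcyclohex-2-en-1-one
Product: 25 (2R,3R,4S)-2-allyl-4-hydroxy-3,4-dimethyl-3-SC-cyclohexan-1-one, via alkyllithium 21 (not isolated), via Grignard reagent 22 (not isolated), via chloromagnesium alkoxide 23 (not isolated), via magnesium enolate 24 (not isolated)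
Conditions: 22 from 20: t-BuLi (2.1 equiv), Et2O, −78 °C, then MgBr2·OEt2, to 0 °C; 23 from 7 (1.3 equiv): t-BuMgCl (1.3 equiv), THF, −78 °C; 22 added to 23, −78 to 0 °C; HMPA, allyl iodide, 0 °C to rt; NH4Cl aq
Reagents that add atoms: allyl iodide ICC=C
Why: Proposed new method: t-BuMgCl turns the C10 hydroxyl of 7 into chloromagnesium alkoxide 23, alkyl/halide exchange with Grignard reagent 22 places the C12 alkyl group on the alkoxide-bound magnesium, and this group is handed through a cyclic transition state to the neighbouring enone β-carbon C11, so that an addition that is sterically blocked and 1,2-prone when intermolecular becomes an intramolecular 1,4-delivery that gives magnesium enolate 24, which allyl iodide then alkylates at C6. The closest known reaction types are the alkoxide-directed (ligand-assisted) conjugate addition of Grignard reagents to 4-oxidocyclohex-2-enones and quinol alkoxides, the chelation-controlled conjugate addition of Grignard reagents to γ-hydroxy alkenenitriles, which does build quaternary carbons, and conjugate addition–enolate allylation sequences; what is new is the combination of a β-methyl enone, a functionalized primary alkyl group and a quaternary carbon next to a tertiary carbinol. No ring is closed. C11 is controlled by the C10 stereocentre, because the alkyl group can only arrive on the face that carries the C10–O–Mg bond, which puts C12 cis to the C10 oxygen and the two methyl groups cis to each other. C6 is controlled by C11 and by the magnesium alkoxide that shields the same lower face: allyl iodide should enter anti to the new C12 chain, and C6 remains open to base equilibration as long as C7 is a ketone. The step needs 1,4- instead of 1,2-addition, syn delivery, and C-allylation at C6 instead of C8 or oxygen; the alkoxide tether (with 23 in slight excess so that no free Grignard reagent remains) secures the first two, and the regiospecifically formed enolate, HMPA and the reactive allylic iodide secure the third.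

Step 15
Reactants: 25 key-step ketone
Product: 26 (2R,3R,4S)-2-allyl-3,4-dimethyl-1-(prop-1-en-2-yl)-3-SC-cyclohexane-1,4-diol (both C1 epimers; C1 = C7)
Conditions: CeCl3, CH2=C(CH3)MgBr (3 equiv), THF, −78 to 0 °C; NH4Cl aq
Reagents that add atoms: isopropenylmagnesium bromide C=C(C)[Mg]Br
Why: 1,2-Addition of the organocerium reagent formed from CH2=C(CH3)MgBr and CeCl3 should reach the hindered, enolizable C7 ketone without epimerizing C6, and the new C7 carbinol centre, formed as a mixture, is destroyed in step 18.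

Step 16
Reactants: 26 tertiary allylic alcohol
Product: 28 (2R,3R,4S)-2-(3-hydroxypropyl)-3,4-dimethyl-1-(prop-1-en-2-yl)-3-SC-cyclohexane-1,4-diol, via B-alkyl-9-BBN adduct 27 (not isolated)
Conditions: 9-BBN (3 equiv), THF, 0 °C to rt; NaOH aq, H2O2, 0 °C
Reagents that add atoms: hydrogen peroxide OO
Why: Hydroboration–oxidation with 9-BBN should select the monosubstituted allyl alkene over the crowded isopropenyl group and the trisubstituted alkenes and give the anti-Markovnikov primary alcohol (C3).

Step 17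
Reactants: 28 triol
Product: 29 3-[(1R,2R,3S)-3,6-dihydroxy-2,3-dimethyl-6-(prop-1-en-2-yl)-2-SC-cyclohexyl]propyl octadecanoate
Conditions: stearoyl chloride (1.1 equiv), pyridine, CH2Cl2, −20 to 0 °C
Reagents that add atoms: stearoyl chloride CCCCCCCCCCCCCCCCCC(=O)Cl
Why: Acylation with an acid chloride should take place only at the single primary hydroxyl group, the two tertiary alcohols being too hindered.

Step 18
Reactants: 29 stearate with tertiary allylic alcohol
Product: 30 3-[(1S,2R,3S,6Z)-3-hydroxy-2,3-dimethyl-6-(1-oxopropan-2-ylidene)-2-SC-cyclohexyl]propyl octadecanoate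
Conditions: C5H5NH[CrO3Cl] (pyridinium chlorochromate), NaOAc, 4 Å molecular sieves, CH2Cl2, rt
Reagents that add atoms: pyridinium chlorochromate [O-][Cr](=O)(=O)Cl.c1cc[nH+]cc1
Why: In the Babler–Dauben oxidative 1,3-transposition the tertiary allylic chromate ester rearranges [3,3] and the transposed primary chromate is oxidized by hexavalent chromium to the enal, and the (Z) geometry (CHO syn to C6) should follow from the rotamer in which the isopropenyl methyl group avoids the substituted C6 side and points to C8.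

Step 19
Reactants: 30 silyl-protected enal
Product: 31 CNP0187319.2, 3-[(1S,2R,3S,6Z)-3-hydroxy-2-[(3E,5R,7E)-5-hydroxy-4,8,12-trimethyltrideca-3,7,11-trien-1-yl]-2,3-dimethyl-6-(1-oxopropan-2-ylidene)cyclohexyl]propyl octadecanoate
Conditions: HF·pyridine, pyridine, THF, 0 °C to rt
Reagents that add atoms: none
Why: Buffered fluoride cleavage of the secondary silyl ether should spare the ester, the enal and the tertiary alcohol and release the C16 hydroxyl.

**Compound list**
1 | 3-ethoxycyclohex-2-en-1-one | CCOC1=CC(=O)CCC1 | starting material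
2 | lithium 5-ethoxycyclohexa-1,5-dien-1-olate (not isolated) | CCOC1=CC(O[Li])=CCC1 | intermediate
3 | (±)-3-ethoxy-6-methylcyclohex-2-en-1-one | CCOC1=CC(=O)C(C)CC1 | intermediate
4 | sodium 5-ethoxy-2-methylcyclohexa-1,5-dien-1-olate (not isolated) | CCOC1=CC(O[Na])=C(C)CC1 | intermediate
5 | (S)-3-ethoxy-6-hydroxy-6-methylcyclohex-2-en-1-one | CCOC1=CC(=O)[C@@](C)(O)CC1 | intermediate
6 | dilithium (1S)-4-ethoxy-1,2-dimethylcyclohex-3-ene-1,2-diolate, C2 epimers (not isolated) | CCOC1=CC(C)(O[Li])[C@@](C)(O[Li])CC1 | intermediate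
7 | (S)-4-hydroxy-3,4-dimethylcyclohex-2-en-1-one | O=C1CC[C@](C)(O)C(C)=C1 | intermediate
8 | 3-[(4-methoxybenzyl)oxy]propan-1-ol | COc1ccc(COCCCO)cc1 | starting material
9 | 3-[(4-methoxybenzyl)oxy]propanal | COc1ccc(COCCC=O)cc1 | intermediate
10 | (E)-5-[(4-methoxybenzyl)oxy]-2-methylpent-2-enal | COc1ccc(COCC/C=C(\C)C=O)cc1 | intermediate
11 | geranyl bromide, (E)-1-bromo-3,7-dimethylocta-2,6-diene | CC(C)=CCC/C(C)=C/CBr | starting material
12 | geranyl p-tolyl sulfone | CC(C)=CCC/C(C)=C/CS(=O)(=O)c1ccc(C)cc1 | intermediate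
13 | α-lithio geranyl p-tolyl sulfone (not isolated) | CC(C)=CCC/C(C)=C/C([Li])S(=O)(=O)c1ccc(C)cc1 | intermediate
14 | (3E,7E)-1-[(4-methoxybenzyl)oxy]-4,8,12-trimethyl-6-(p-tolylsulfonyl)trideca-3,7,11-trien-5-ol, diastereomer mixture | COc1ccc(COCC/C=C(\C)C(O)C(/C=C(\C)CCC=C(C)C)S(=O)(=O)c2ccc(C)cc2)cc1 | intermediate
15 | (3E,7E)-1-[(4-methoxybenzyl)oxy]-4,8,12-trimethyl-6-(p-tolylsulfonyl)trideca-3,7,11-trien-5-one | COc1ccc(COCC/C=C(\C)C(=O)C(/C=C(\C)CCC=C(C)C)S(=O)(=O)c2ccc(C)cc2)cc1 | intermediate
16 | (3E,7E)-1-[(4-methoxybenzyl)oxy]-4,8,12-trimethyltrideca-3,7,11-trien-5-one | COc1ccc(COCC/C=C(\C)C(=O)C/C=C(\C)CCC=C(C)C)cc1 | intermediate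
17 | (3E,5R,7E)-1-[(4-methoxybenzyl)oxy]-4,8,12-trimethyltrideca-3,7,11-trien-5-ol | COc1ccc(COCC/C=C(\C)[C@H](O)C/C=C(\C)CCC=C(C)C)cc1 | intermediate
18 | tert-butyldimethylsilyl ether of 17 | COc1ccc(COCC/C=C(\C)[C@H](O[Si](C)(C)C(C)(C)C)C/C=C(\C)CCC=C(C)C)cc1 | intermediate
19 | (3E,5R,7E)-5-(tert-butyldimethylsilyloxy)-4,8,12-trimethyltrideca-3,7,11-trien-1-ol | OCC/C=C(\C)[C@H](O[Si](C)(C)C(C)(C)C)C/C=C(\C)CCC=C(C)C | intermediate
20 | (3E,5R,7E)-5-(tert-butyldimethylsilyloxy)-1-iodo-4,8,12-trimethyltrideca-3,7,11-triene | ICC/C=C(\C)[C@H](O[Si](C)(C)C(C)(C)C)C/C=C(\C)CCC=C(C)C | intermediate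
21 | SC-lithium, alkyllithium from 20 (not isolated) | [Li]CC/C=C(\C)[C@H](O[Si](C)(C)C(C)(C)C)C/C=C(\C)CCC=C(C)C | intermediate
22 | SC-magnesium bromide, Grignard reagent (not isolated) | Br[Mg]CC/C=C(\C)[C@H](O[Si](C)(C)C(C)(C)C)C/C=C(\C)CCC=C(C)C | intermediate
23 | chloromagnesium alkoxide of 7 (not isolated) | O=C1CC[C@](C)(O[Mg]Cl)C(C)=C1 | intermediate
24 | bromomagnesium C7 enolate / chloromagnesium C10 alkoxide of the 1,4-adduct (not isolated) | C1=C(O[Mg]Br)CC[C@](C)(O[Mg]Cl)[C@]1(C)CC/C=C(\C)[C@H](O[Si](C)(C)C(C)(C)C)C/C=C(\C)CCC=C(C)C | intermediate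
25 | (2R,3R,4S)-2-allyl-4-hydroxy-3,4-dimethyl-3-SC-cyclohexan-1-one | C=CC[C@H]1C(=O)CC[C@](C)(O)[C@]1(C)CC/C=C(\C)[C@H](O[Si](C)(C)C(C)(C)C)C/C=C(\C)CCC=C(C)C | intermediate
26 | (2R,3R,4S)-2-allyl-3,4-dimethyl-1-(prop-1-en-2-yl)-3-SC-cyclohexane-1,4-diol, C1 epimers | C=CC[C@H]1C(O)(C(C)=C)CC[C@](C)(O)[C@]1(C)CC/C=C(\C)[C@H](O[Si](C)(C)C(C)(C)C)C/C=C(\C)CCC=C(C)C | intermediate
27 | B-alkyl-9-borabicyclo[3.3.1]nonane from 26, boron on C3 (not isolated) | B3(C4CCCC3CCC4)CCC[C@H]1C(O)(C(C)=C)CC[C@](C)(O)[C@]1(C)CC/C=C(\C)[C@H](O[Si](C)(C)C(C)(C)C)C/C=C(\C)CCC=C(C)C | intermediate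
28 | (2R,3R,4S)-2-(3-hydroxypropyl)-3,4-dimethyl-1-(prop-1-en-2-yl)-3-SC-cyclohexane-1,4-diol, C1 epimers | OCCC[C@H]1C(O)(C(C)=C)CC[C@](C)(O)[C@]1(C)CC/C=C(\C)[C@H](O[Si](C)(C)C(C)(C)C)C/C=C(\C)CCC=C(C)C | intermediate
29 | 3-[(1R,2R,3S)-3,6-dihydroxy-2,3-dimethyl-6-(prop-1-en-2-yl)-2-SC-cyclohexyl]propyl octadecanoate, C6 epimers | CCCCCCCCCCCCCCCCCC(=O)OCCC[C@H]1C(O)(C(C)=C)CC[C@](C)(O)[C@]1(C)CC/C=C(\C)[C@H](O[Si](C)(C)C(C)(C)C)C/C=C(\C)CCC=C(C)C | intermediate
30 | 3-[(1S,2R,3S,6Z)-3-hydroxy-2,3-dimethyl-6-(1-oxopropan-2-ylidene)-2-SC-cyclohexyl]propyl octadecanoate | CCCCCCCCCCCCCCCCCC(=O)OCCC[C@H]1/C(=C(/C)C=O)CC[C@](C)(O)[C@]1(C)CC/C=C(\C)[C@H](O[Si](C)(C)C(C)(C)C)C/C=C(\C)CCC=C(C)C | intermediate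
31 | CNP0187319.2, 3-[(1S,2R,3S,6Z)-3-hydroxy-2-[(3E,5R,7E)-5-hydroxy-4,8,12-trimethyltrideca-3,7,11-trien-1-yl]-2,3-dimethyl-6-(1-oxopropan-2-ylidene)cyclohexyl]propyl octadecanoate | CCCCCCCCCCCCCCCCCC(=O)OCCC[C@H]1/C(=C(/C)C=O)CC[C@](C)(O)[C@]1(C)CC/C=C(\C)[C@H](O)C/C=C(\C)CCC=C(C)C | target

**Step count and risks**
Total: 19 steps (3 to enone 7, 10 to iodide 20, the key step, 5 finishing steps). Longest linear sequence: 15 steps (steps 4, 5 and 7 to 19, from 8).

Most likely to fail:

1. Step 14 (Proposed new method). What may go wrong: the Grignard reagent adds to the C7 carbonyl instead of being delivered to the hindered β-carbon, or transfer does not occur at all; the allylation at C6 may also show poor facial selectivity or proton transfer to C8. Fallback (known reactions only), setting out from 5 and from alkyllithium 21 (made from 20 as in step 14) and returning at 25: 5 is silylated (Me3SiCl, imidazole) to (S)-3-ethoxy-6-methyl-6-(trimethylsilyloxy)cyclohex-2-en-1-one F1. 21 adds to the ketone carbonyl of F1 and dilute HCl work-up (Stork–Danheiser transposition, which also removes the silyl group) forms the C11–C12 bond and gives (S)-4-hydroxy-4-methyl-3-SC-cyclohex-2-en-1-one F2. Resilylation (Me3SiOTf, 2,6-lutidine) gives its trimethylsilyl ether F3. Me2CuLi/Me3SiCl adds the methyl group to C11 anti to the C10 silyloxy group, the usual sense for 4-silyloxycyclohexenones, and gives the C7 trimethylsilyl enol ether F4. MeLi regenerates the lithium enolate regiospecifically and allyl iodide gives the C10 trimethylsilyl ether of 25 F5, which is equilibrated at C6 with NaOMe if needed. Citric acid in methanol removes the tertiary silyl ether and returns to 25.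

2. Step 2. What may go wrong: low or reversed enantioselection in the oxygen transfer to the tetrasubstituted enolate. Fallback, setting out from commercial 3,4-dimethylphenol and returning at 25: oxidative dearomatization (PhI(OAc)2, MeCN/H2O) gives racemic 4-hydroxy-3,4-dimethylcyclohexa-2,5-dien-1-one F6. Hydrogenation of the disubstituted C=C only (H2, RhCl(PPh3)3) gives racemic 4-hydroxy-3,4-dimethylcyclohex-2-en-1-one F7. F7 is taken through step 14 with enantiopure 22, which forms 25 together with the (2S,3S,4R)-ring diastereomer of 25 F8; the two are separated by chromatography and the route continues from 25.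

3. Step 18. What may go wrong: slow chromate transposition at the crowded C7 carbinol, with competing dehydration, ether formation with the C10 hydroxyl, and an unfavourable Z/E ratio at the tetrasubstituted alkene. Fallback, setting out from 29 and returning at 30: catalytic Ph3SiOReO3 (Et2O, −50 to 0 °C) effects the 1,3-transposition without oxidant under equilibrating conditions to the primary allylic alcohol 3-[(1S,2R,3S,6Z)-3-hydroxy-6-(1-hydroxypropan-2-ylidene)-2,3-dimethyl-2-SC-cyclohexyl]propyl octadecanoate F9. The Z isomer is separated and MnO2 oxidizes it to 30.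

**Further compounds**
F1 | step 14 | (S)-3-ethoxy-6-methyl-6-(trimethylsilyloxy)cyclohex-2-en-1-one | CCOC1=CC(=O)[C@@](C)(O[Si](C)(C)C)CC1
F2 | step 14 | (S)-4-hydroxy-4-methyl-3-SC-cyclohex-2-en-1-one | O=C1CC[C@](C)(O)C(CC/C=C(\C)[C@H](O[Si](C)(C)C(C)(C)C)C/C=C(\C)CCC=C(C)C)=C1
F3 | step 14 | trimethylsilyl ether of F2 | O=C1CC[C@](C)(O[Si](C)(C)C)C(CC/C=C(\C)[C@H](O[Si](C)(C)C(C)(C)C)C/C=C(\C)CCC=C(C)C)=C1
F4 | step 14 | C7 trimethylsilyl enol ether of the methyl 1,4-adduct (C10 OSiMe3, C10 and C11 as in 25) | C1=C(O[Si](C)(C)C)CC[C@](C)(O[Si](C)(C)C)[C@]1(C)CC/C=C(\C)[C@H](O[Si](C)(C)C(C)(C)C)C/C=C(\C)CCC=C(C)C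
F5 | step 14 | C10 trimethylsilyl ether of 25 | C=CC[C@H]1C(=O)CC[C@](C)(O[Si](C)(C)C)[C@]1(C)CC/C=C(\C)[C@H](O[Si](C)(C)C(C)(C)C)C/C=C(\C)CCC=C(C)C
F6 | step 2 | (±)-4-hydroxy-3,4-dimethylcyclohexa-2,5-dien-1-one | CC1=CC(=O)C=CC1(C)O
F7 | step 2 | (±)-4-hydroxy-3,4-dimethylcyclohex-2-en-1-one | CC1=CC(=O)CCC1(C)O
F8 | step 2 | (2S,3S,4R)-ring diastereomer of 25 | C=CC[C@@H]1C(=O)CC[C@@](C)(O)[C@@]1(C)CC/C=C(\C)[C@H](O[Si](C)(C)C(C)(C)C)C/C=C(\C)CCC=C(C)C
F9 | step 18 | 3-[(1S,2R,3S,6Z)-3-hydroxy-6-(1-hydroxypropan-2-ylidene)-2,3-dimethyl-2-SC-cyclohexyl]propyl octadecanoate | CCCCCCCCCCCCCCCCCC(=O)OCCC[C@H]1/C(=C(/C)CO)CC[C@](C)(O)[C@]1(C)CC/C=C(\C)[C@H](O[Si](C)(C)C(C)(C)C)C/C=C(\C)CCC=C(C)C
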